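## Structural features

Broussoflavonol B is a 3-methoxyflavone: a benzo ring A (C4a, C5, C6, C7, C8, C8a) is fused to a γ-pyrone ring C (O1, C2, C3, C4), which carries the catechol ring B on C2 and a methyl ether on C3. Ring A bears no hydrogen: oxygen at C5, C7 and C8a alternates with carbon substituents at C4a (the C4 carbonyl), C6 and C8 (two 3-methylbut-2-enyl groups), so it is a doubly C-prenylated acylphloroglucinol. There is no stereocenter and no configured double bond, so every difficulty is one of regiochemistry and chemoselectivity. The fragile groups are the two prenyl chains, which cyclise onto a neighbouring free phenol under Brønsted or Lewis acid and do not tolerate electrophilic halogen, peracid or hydrogenation, and the catechol, which oxidises in basic air. The C3 methyl ether must be told apart from four phenolic hydroxyls, so it is best brought in as an ether and never exposed to ether-cleaving Lewis acids. The real difficulty is ring A: two prenyl groups must sit on carbon (not on oxygen, not twice on one carbon) of a phloroglucinol, with exactly one position left for the acyl carbon. The feature that the key step exploits is that ring A, read around the ring, consists of three head-to-tail C(O)–C units, C8a(O)–C4a, C5(O)–C6(prenyl) and C7(O)–C8(prenyl), two of them the same oxygenated prenyl-alkyne unit and the third a ketene unit, and that the ring is symmetric about the C4a···C7 axis, so either oxygen next to C4a may become O1. In one sentence, the route is a Danheiser benzannulation of a 3-siloxy-2-prenylcyclobutenone with a prenylated siloxyalkyne that builds ring A with both prenyl groups and all three oxygens already in place.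

## Logic of the disconnections

**26 from 25.** Bonds cut: the four O–Si bonds at O5, O7, O3′ and O4′. The two ring-A silyl ethers come out of the benzannulation at no cost and flank both prenyl groups, so no free phenol can cyclise onto a prenyl chain during the route; the same group on ring B allows one final unmasking. Gain: one protecting-group type for four phenols, and the catechol stays hidden until the last step. Demand: a fluoride source that is neither strongly basic nor acidic.

**25 from 22.** Bond cut: O1–C2 of ring C, with loss of water (23 and 24 are passed through). An o-hydroxyaryl 1,3-diketone closes to the γ-pyrone under mild acid and carries the C3 methoxy group as a plain ether. Gain: ring C becomes an open three-carbon chain with C2 and C4 as carbonyls. Demand: the acid must cleave only the chelated acetal of 22 and spare the silyl ethers and the prenyl groups.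

**22 from 18 and 20.** Bond cut: C2–C3. C3 is the α-carbon of a ketone and C2 an acyl carbon, so a crossed Claisen condensation applies. Gain: ring B leaves as 20, one step from commercial 19, and 18 is a simple methoxymethyl ketone with a single enolisable site. Demand: the enolate 21 must be acylated on carbon.

**18 from 15 and 16.** Bond cut: C4a–C4. C4a is the only C–H of ring A in 15 and lies next to the acetal oxygen, so it can be lithiated (17) without any Lewis acid near the prenyl groups. Gain: C4, C3 and the methoxy group come from commercial 16 in one operation. Demand: ring lithiation must be faster than deprotonation of a prenyl CH2 and than silyl migration from the neighbouring oxygen.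

**15 from 14.** Bond cut: the O–CH2 bond of the acetal. The free hydroxyl of 14 is the future O1; the acetal masks it and directs the metalation. Gain: small. Demand: none beyond a non-acidic alkylation.

**14 from 9 and 6 (key disconnection).** Bonds cut: C8–C8a and C6–C7; the ring is then opened at C4a–C8a, which is the C4–C1 bond of 9 and is broken and re-formed during the step. Gain: a hexasubstituted benzene is reduced to a four-membered ring and an alkyne that share the same prenyl–C≡C–O unit. The three oxygens emerge differentiated (one free hydroxyl, two silyl ethers) and the single remaining C–H is the future C4a. Demand: head-to-tail orientation of the ketene–alkyne cycloaddition, and ring opening of 9 at a temperature that 6 tolerates.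

**9 from 6 and 7.** Bonds cut: C4a–C5 (C4–C3 of 9) and the C1–C2 bond of 9, which is sacrificial and is broken again in the key step. A ketene (8, from 7) adds to the same alkyne 6, so ring A is assembled from two molecules of 6 and one two-carbon unit. Demand: 8 must be trapped by 6 faster than it dimerises.

**6 from 3, and 3 from 1 and 2.** Bonds cut: O–Si and C(sp)–O of 6, then the C(sp3)–C(sp) bond of 3. Gain: the whole prenylated two-carbon oxygenated unit comes from two commercial reagents. Demand: substitution at the primary carbon of 1, and O- rather than C-silylation of 5.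

**20 from 19.** Bonds cut: two O–Si bonds. Gain: ring B from a commercial ester. Demand: none special.

## Other disconnections considered

Alternative 1: This is the plan that comes to mind first. It cuts O1–C2 and C3–O of ring C and leaves ring A to direct alkylation. The commercial unprenylated acylphloroglucinol would be C-prenylated twice with 1 to give A1. After acetal protection, aldol condensation with a protected catechol aldehyde would give chalcone A2. The forward key step is Algar–Flynn–Oyamada oxidative cyclisation of A2 to flavonol A3, followed by O-methylation at C3 and deprotection. The chosen plan is preferred on three grounds: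
- The phloroglucinol anion is ambident and each alkylation product is still a nucleophile, so O-alkylation and mono-, di- and geminal dialkylation (with dearomatisation) are expected to compete. The substitution pattern of ring A would rest on a statistical step.
- A chalcone with a 6′-substituent, such as A2, is twisted about the aryl–carbonyl bond, which is expected to favour five-membered closure to an aurone over six-membered closure to A3.
- The C3 oxygen must be methylated afterwards instead of arriving as an ether. The step count would be similar, but two steps would have poor selectivity.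

Alternative 2: This cuts the C2–C1′ bond between ring C and ring B. The forward key step is an oxidative Heck-type C–H arylation of C2–H of chromone A4 with arylboronic acid A5 under Pd(OAc)2 and an oxidant, giving A6. The chosen plan is preferred on three grounds:
- The cut simplifies the easy end of the molecule. A4 still contains the complete hexasubstituted ring A, so the bis-prenylation problem is untouched.
- Arylpalladium addition across C2=C3 places palladium on the fully substituted, methoxy-bearing C3. The β-hydride elimination at C2 is then possible only after isomerisation through the oxygen-bound enolate.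
- Divalent palladium under oxidative conditions is expected to engage the prenyl alkenes, by π-allyl formation or oxypalladation from a neighbouring oxygen.

Alternative 3: This cuts both aryl–prenyl bonds at the end, on an intact flavone. The forward key step is a twofold Suzuki–Miyaura coupling of the 6,8-diiodoflavone A7 with the prenylboronic ester A8 to give A9. The chosen plan is preferred on three grounds:
- Each C–I bond is flanked by two oxygen-bearing carbons, so two couplings at di-ortho-substituted positions are needed and protodeiodination is a likely competitor.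
- Allyl transfer from boron can deliver the prenyl or the 1,1-dimethylallyl isomer at each site, so ligand control would have to be complete twice.
- A full 3-O-methylquercetin synthesis with ring-A and ring-B hydroxyls differentiated is needed before A7, which makes the route longer. In the chosen plan each prenyl group is an alkyne substituent from the start and cannot end up on oxygen or in the branched form.

Key step: step 4

Remark: the target has no stereocenter and no configured double bond, so its SMILES carries no stereodescriptor; ketene is taken to be generated in the flask from acetyl chloride.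

## Steps

Step 1
Reactants: 1 1-bromo-3-methylbut-2-ene; 2 ethynylmagnesium bromide
Product: 3 5-methylhex-4-en-1-yne
Conditions: CuCl (5 mol %), THF, 0 °C → rt; distillation
Reagents that add atoms: none
Why: Copper-catalysed coupling of an alkynyl Grignard reagent with an allylic bromide; attack at the primary carbon of 1 is expected because the other allylic terminus is fully substituted.

Step 2
Reactants: 3 5-methylhex-4-en-1-yne
Product: 6 triisopropyl[(5-methylhex-4-en-1-yn-1-yl)oxy]silane, via lithium acetylide 4 (not isolated), via lithium ynolate 5 (not isolated)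
Conditions: n-BuLi, THF, −78 °C; t-BuOOLi (from t-BuOOH and LiN(SiMe3)2), −78 → 0 °C; TIPSOTf, −78 °C → rt
Reagents that add atoms: tert-butyl hydroperoxide, CC(C)(C)OO (used as its lithium salt, gives the ynol oxygen); triisopropylsilyl trifluoromethanesulfonate, CC(C)[Si](C(C)C)(C(C)C)OS(=O)(=O)C(F)(F)F
Why: Acetylide 4 is oxidised at carbon by the electrophilic oxygen of lithium tert-butyl peroxide to ynolate 5 (electrophilic oxygenation of an acetylide), and the bulky silyl triflate then silylates 5 on oxygen, the established route from terminal alkynes to triisopropylsilyl ynol ethers.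

Step 3
Reactants: 6 triisopropyl[(5-methylhex-4-en-1-yn-1-yl)oxy]silane; 7 acetyl chloride
Product: 9 2-(3-methylbut-2-en-1-yl)-3-[(triisopropylsilyl)oxy]cyclobut-2-en-1-one, via ketene 8 (not isolated)
Conditions: Et3N, Et2O, 0 °C → rt, slow addition of 7; filtration under N2, used crude
Reagents that add atoms: none
Why: Triethylamine dehydrochlorinates 7 to ketene 8, which the electron-rich siloxyalkyne traps in a [2+2] cycloaddition; the nucleophilic prenyl-bearing alkyne carbon attacks the ketene carbonyl carbon, so the siloxy group ends at C3 and the prenyl group at C2, and the CH2–C(OSi) bond formed here becomes C4a–C5 of the target.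

Step 4
Reactants: 9 2-(3-methylbut-2-en-1-yl)-3-[(triisopropylsilyl)oxy]cyclobut-2-en-1-one; 6 triisopropyl[(5-methylhex-4-en-1-yn-1-yl)oxy]silane
Product: 14 2,4-bis(3-methylbut-2-en-1-yl)-3,5-bis[(triisopropylsilyl)oxy]phenol, via vinylketene 10 (not isolated), via vinylcyclobutenone 11 (not isolated), via dienylketene 12 (not isolated), via cyclohexadienone 13 (not isolated)
Conditions: degassed toluene, 80 → 110 °C, slow addition of 9 to 6 (1.5 equiv)
Reagents that add atoms: none
Why: On heating, 9 undergoes reversible 4π electrocyclic opening to the (1-siloxyvinyl)ketene 10, which 6 captures in a [2+2] cycloaddition in which the nucleophilic prenyl-bearing alkyne carbon bonds to the ketene carbonyl carbon (new C8–C8a bond) and the oxygen-bearing alkyne carbon to the ketene α-carbon (new C6–C7 bond), giving 11. A second 4π opening of 11 gives dienylketene 12, and thermal disrotatory 6π electrocyclisation between the ketene carbon and the terminal CH2 closes the six-membered carbocycle ring A at C4a–C8a to give 13, which tautomerises irreversibly to phenol 14. The closest known reaction type is the Danheiser benzannulation of cyclobutenones with siloxyalkynes, which delivers resorcinol monosilyl ethers; the 3-siloxy group of 9 only adds the third oxygen. No stereocenter is created: the stereocenter of 11 and the double-bond geometry of 12 are transient, and since ring opening of 11 is reversible only the isomer of 12 with the siloxyvinyl group turned inward drains to product. The selectivity that the step needs is the orientation of the [2+2] event, and it is secured by the polarisation of both partners (nucleophilic β-carbon of the ynol ether, electrophilic sp carbon of the ketene), so the three oxygens end up 1,3,5, both prenyl groups flank the central siloxy group, and the only C–H is the future C4a. The trisubstituted prenyl alkenes are far poorer ketene acceptors than the ynol ether and sit one carbon from the ketene, too close for an intramolecular [2+2] reaction. Slow addition of 9 to an excess of 6 keeps the ketene concentration low and limits acylation of 14 by 10.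

Step 5
Reactants: 14 2,4-bis(3-methylbut-2-en-1-yl)-3,5-bis[(triisopropylsilyl)oxy]phenol
Product: 15 1-(methoxymethoxy)-2,4-bis(3-methylbut-2-en-1-yl)-3,5-bis[(triisopropylsilyl)oxy]benzene
Conditions: MOMCl, i-Pr2NEt, CH2Cl2, 0 °C → rt
Reagents that add atoms: chloromethyl methyl ether, COCCl
Why: Standard O-alkylation of a phenol with a chloromethyl ether; the acetal masks the future O1 and is the directing group for the next step.

Step 6
Reactants: 15 1-(methoxymethoxy)-2,4-bis(3-methylbut-2-en-1-yl)-3,5-bis[(triisopropylsilyl)oxy]benzene; 16 N,2-dimethoxy-N-methylacetamide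
Product: 18 2-methoxy-1-{2-(methoxymethoxy)-3,5-bis(3-methylbut-2-en-1-yl)-4,6-bis[(triisopropylsilyl)oxy]phenyl}ethan-1-one, via aryllithium 17 (not isolated)
Conditions: s-BuLi, TMEDA, THF, −78 → −40 °C; then 16, −78 → 0 °C
Reagents that add atoms: none
Why: Directed ortho metalation: the acetal oxygen delivers the base to the only aromatic C–H, and aryllithium 17 adds once to the Weinreb amide because the chelated tetrahedral adduct survives until work-up (Weinreb ketone synthesis); the low temperature disfavours silyl migration from the neighbouring oxygen to carbon.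

Step 7
Reactants: 19 methyl 3,4-dihydroxybenzoate
Product: 20 methyl 3,4-bis[(triisopropylsilyl)oxy]benzoate
Conditions: TIPSOTf, 2,6-lutidine, CH2Cl2, 0 °C → rt
Reagents that add atoms: triisopropylsilyl trifluoromethanesulfonate, CC(C)[Si](C(C)C)(C(C)C)OS(=O)(=O)C(F)(F)F
Why: Silylation of both catechol hydroxyls with the reactive silyl triflate and a hindered base; the ester is untouched.

Step 8
Reactants: 18 2-methoxy-1-{2-(methoxymethoxy)-3,5-bis(3-methylbut-2-en-1-yl)-4,6-bis[(triisopropylsilyl)oxy]phenyl}ethan-1-one; 20 methyl 3,4-bis[(triisopropylsilyl)oxy]benzoate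
Product: 22 1-{2-(methoxymethoxy)-3,5-bis(3-methylbut-2-en-1-yl)-4,6-bis[(triisopropylsilyl)oxy]phenyl}-3-{3,4-bis[(triisopropylsilyl)oxy]phenyl}-2-methoxypropane-1,3-dione, via lithium enolate 21 (not isolated)
Conditions: LiN(SiMe3)2 (3 equiv), THF, −78 °C; then 20, −78 °C → rt
Reagents that add atoms: none
Why: Crossed Claisen condensation: the chelated lithium enolate 21, the only enolate that can form, is acylated on carbon by the non-enolisable ester 20, and deprotonation of the resulting 1,3-diketone by the excess base drives the equilibrium.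

Step 9
Reactants: 22 1-{2-(methoxymethoxy)-3,5-bis(3-methylbut-2-en-1-yl)-4,6-bis[(triisopropylsilyl)oxy]phenyl}-3-{3,4-bis[(triisopropylsilyl)oxy]phenyl}-2-methoxypropane-1,3-dione
Product: 25 3-methoxy-6,8-bis(3-methylbut-2-en-1-yl)-5,7-bis[(triisopropylsilyl)oxy]-2-{3,4-bis[(triisopropylsilyl)oxy]phenyl}-4H-chromen-4-one, via hydroxy diketone 23 (not isolated), via hemiketal 24 (not isolated)
Conditions: HCl (1 M in MeOH), THF, rt → 45 °C
Reagents that add atoms: none
Why: The acetal ortho to the ketone is cleaved by mild methanolic acid (acetal exchange), the freed phenol of 23 adds to the ring-B carbonyl to give hemiketal 24, and acid-catalysed loss of water gives the γ-pyrone (cyclodehydration of an o-hydroxyaryl 1,3-diketone, the closing stage of the Baker–Venkataraman flavone synthesis). Aryl triisopropylsilyl ethers should withstand these conditions and, flanking both prenyl groups, leave no free phenol to cyclise onto them.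

Step 10
Reactants: 25 3-methoxy-6,8-bis(3-methylbut-2-en-1-yl)-5,7-bis[(triisopropylsilyl)oxy]-2-{3,4-bis[(triisopropylsilyl)oxy]phenyl}-4H-chromen-4-one
Product: 26 Broussoflavonol B
Conditions: Bu4NF (6 equiv), AcOH (6 equiv), THF, 0 °C → rt, under argon
Reagents that add atoms: none
Why: Fluoride cleaves the four aryl silyl ethers by Si–F bond formation; acetic acid buffers the phenoxides so that the catechol is not oxidised and the prenyl groups never meet strong acid.

## Compound list

1 | 1-bromo-3-methylbut-2-ene (prenyl bromide) | CC(C)=CCBr | starting material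
2 | ethynylmagnesium bromide | C#C[Mg]Br | starting material
3 | 5-methylhex-4-en-1-yne | CC(C)=CCC#C | intermediate
4 | (5-methylhex-4-en-1-yn-1-yl)lithium (lithium acetylide; not isolated) | CC(C)=CCC#C[Li] | intermediate
5 | lithium 5-methylhex-4-en-1-yn-1-olate (lithium ynolate; not isolated) | CC(C)=CCC#C[O-].[Li+] | intermediate
6 | triisopropyl[(5-methylhex-4-en-1-yn-1-yl)oxy]silane | CC(C)=CCC#CO[Si](C(C)C)(C(C)C)C(C)C | intermediate
7 | acetyl chloride | CC(=O)Cl | starting material
8 | ketene (ethenone; not isolated) | C=C=O | intermediate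
9 | 2-(3-methylbut-2-en-1-yl)-3-[(triisopropylsilyl)oxy]cyclobut-2-en-1-one | O=C1CC(O[Si](C(C)C)(C(C)C)C(C)C)=C1CC=C(C)C | intermediate
10 | 2-(3-methylbut-2-en-1-yl)-3-[(triisopropylsilyl)oxy]buta-1,3-dien-1-one (vinylketene; not isolated) | O=C=C(CC=C(C)C)C(=C)O[Si](C(C)C)(C(C)C)C(C)C | intermediate
11 | 2,4-bis(3-methylbut-2-en-1-yl)-3-[(triisopropylsilyl)oxy]-4-{1-[(triisopropylsilyl)oxy]ethenyl}cyclobut-2-en-1-one (vinylcyclobutenone; racemic; not isolated) | O=C1C(CC=C(C)C)=C(O[Si](C(C)C)(C(C)C)C(C)C)C1(CC=C(C)C)C(=C)O[Si](C(C)C)(C(C)C)C(C)C | intermediate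
12 | (3E)-2,4-bis(3-methylbut-2-en-1-yl)-3,5-bis[(triisopropylsilyl)oxy]hexa-1,3,5-trien-1-one (dienylketene, ketene carbon and siloxyvinyl group cis; not isolated) | O=C=C(CC=C(C)C)/C(O[Si](C(C)C)(C(C)C)C(C)C)=C(/CC=C(C)C)C(=C)O[Si](C(C)C)(C(C)C)C(C)C | intermediate
13 | 2,4-bis(3-methylbut-2-en-1-yl)-3,5-bis[(triisopropylsilyl)oxy]cyclohexa-2,4-dien-1-one (cyclohexadienone; not isolated) | O=C1CC(O[Si](C(C)C)(C(C)C)C(C)C)=C(CC=C(C)C)C(O[Si](C(C)C)(C(C)C)C(C)C)=C1CC=C(C)C | intermediate
14 | 2,4-bis(3-methylbut-2-en-1-yl)-3,5-bis[(triisopropylsilyl)oxy]phenol | Oc1cc(O[Si](C(C)C)(C(C)C)C(C)C)c(CC=C(C)C)c(O[Si](C(C)C)(C(C)C)C(C)C)c1CC=C(C)C | intermediate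
15 | 1-(methoxymethoxy)-2,4-bis(3-methylbut-2-en-1-yl)-3,5-bis[(triisopropylsilyl)oxy]benzene | COCOc1cc(O[Si](C(C)C)(C(C)C)C(C)C)c(CC=C(C)C)c(O[Si](C(C)C)(C(C)C)C(C)C)c1CC=C(C)C | intermediate
16 | N,2-dimethoxy-N-methylacetamide | COCC(=O)N(C)OC | starting material
17 | {2-(methoxymethoxy)-3,5-bis(3-methylbut-2-en-1-yl)-4,6-bis[(triisopropylsilyl)oxy]phenyl}lithium (aryllithium; not isolated) | [Li]c1c(OCOC)c(CC=C(C)C)c(O[Si](C(C)C)(C(C)C)C(C)C)c(CC=C(C)C)c1O[Si](C(C)C)(C(C)C)C(C)C | intermediate
18 | 2-methoxy-1-{2-(methoxymethoxy)-3,5-bis(3-methylbut-2-en-1-yl)-4,6-bis[(triisopropylsilyl)oxy]phenyl}ethan-1-one | COCC(=O)c1c(OCOC)c(CC=C(C)C)c(O[Si](C(C)C)(C(C)C)C(C)C)c(CC=C(C)C)c1O[Si](C(C)C)(C(C)C)C(C)C | intermediate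
19 | methyl 3,4-dihydroxybenzoate | COC(=O)c1ccc(O)c(O)c1 | starting material
20 | methyl 3,4-bis[(triisopropylsilyl)oxy]benzoate | COC(=O)c1ccc(O[Si](C(C)C)(C(C)C)C(C)C)c(O[Si](C(C)C)(C(C)C)C(C)C)c1 | intermediate
21 | lithium (Z)-enolate of 18 (not isolated) | CO/C=C(\[O-])c1c(OCOC)c(CC=C(C)C)c(O[Si](C(C)C)(C(C)C)C(C)C)c(CC=C(C)C)c1O[Si](C(C)C)(C(C)C)C(C)C.[Li+] | intermediate
22 | 1-{2-(methoxymethoxy)-3,5-bis(3-methylbut-2-en-1-yl)-4,6-bis[(triisopropylsilyl)oxy]phenyl}-3-{3,4-bis[(triisopropylsilyl)oxy]phenyl}-2-methoxypropane-1,3-dione (racemic, enolisable) | COC(C(=O)c1ccc(O[Si](C(C)C)(C(C)C)C(C)C)c(O[Si](C(C)C)(C(C)C)C(C)C)c1)C(=O)c1c(OCOC)c(CC=C(C)C)c(O[Si](C(C)C)(C(C)C)C(C)C)c(CC=C(C)C)c1O[Si](C(C)C)(C(C)C)C(C)C | intermediate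
23 | 1-{2-hydroxy-3,5-bis(3-methylbut-2-en-1-yl)-4,6-bis[(triisopropylsilyl)oxy]phenyl}-3-{3,4-bis[(triisopropylsilyl)oxy]phenyl}-2-methoxypropane-1,3-dione (hydroxy diketone; racemic; not isolated) | COC(C(=O)c1ccc(O[Si](C(C)C)(C(C)C)C(C)C)c(O[Si](C(C)C)(C(C)C)C(C)C)c1)C(=O)c1c(O)c(CC=C(C)C)c(O[Si](C(C)C)(C(C)C)C(C)C)c(CC=C(C)C)c1O[Si](C(C)C)(C(C)C)C(C)C | intermediate
24 | 2-hydroxy-3-methoxy-6,8-bis(3-methylbut-2-en-1-yl)-5,7-bis[(triisopropylsilyl)oxy]-2-{3,4-bis[(triisopropylsilyl)oxy]phenyl}chroman-4-one (hemiketal; mixture of racemic diastereomers; not isolated) | COC1C(=O)c2c(O[Si](C(C)C)(C(C)C)C(C)C)c(CC=C(C)C)c(O[Si](C(C)C)(C(C)C)C(C)C)c(CC=C(C)C)c2OC1(O)c1ccc(O[Si](C(C)C)(C(C)C)C(C)C)c(O[Si](C(C)C)(C(C)C)C(C)C)c1 | intermediate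
25 | 3-methoxy-6,8-bis(3-methylbut-2-en-1-yl)-5,7-bis[(triisopropylsilyl)oxy]-2-{3,4-bis[(triisopropylsilyl)oxy]phenyl}-4H-chromen-4-one | COc1c(-c2ccc(O[Si](C(C)C)(C(C)C)C(C)C)c(O[Si](C(C)C)(C(C)C)C(C)C)c2)oc2c(CC=C(C)C)c(O[Si](C(C)C)(C(C)C)C(C)C)c(CC=C(C)C)c(O[Si](C(C)C)(C(C)C)C(C)C)c2c1=O | intermediate
26 | Broussoflavonol B, 2-(3,4-dihydroxyphenyl)-5,7-dihydroxy-3-methoxy-6,8-bis(3-methylbut-2-en-1-yl)-4H-chromen-4-one | COc1c(-c2ccc(O)c(O)c2)oc2c(CC=C(C)C)c(O)c(CC=C(C)C)c(O)c2c1=O | target

## Step count and least certain steps

Total steps: 10. Longest linear sequence: 9 steps (steps 1 to 6, 8, 9 and 10); step 7 is a one-step side branch.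

**Step 4 (key step).** The most likely failure is insufficient ring opening of 9 at a temperature that 6 tolerates. The 3-siloxy group makes 9 a vinylogous silyl ester and stabilises the four-membered ring, so the vinylketene may form only in a range where the siloxyalkyne isomerises by silyl shift to a silylketene. Acylation of the product phenol by ketene intermediates could further stall the reaction. The fallback sets out from 1 and returns to the route at 18, taking ring A from phloroglucinol. Hoesch acylation of phloroglucinol with methoxyacetonitrile (ZnCl2, HCl, Et2O; then hot water) would give 2-methoxy-1-(2,4,6-trihydroxyphenyl)ethan-1-one F1. Twofold C-prenylation with 1 (aqueous KOH, 0 °C) would give 1-[2,4,6-trihydroxy-3,5-bis(3-methylbut-2-en-1-yl)phenyl]-2-methoxyethan-1-one F2, to be separated from mono- and over-alkylated material. Silylation of the two hydroxyls that are not held in the hydrogen bond to the ketone (TIPSOTf, 2,6-lutidine, CH2Cl2) would give 1-{2-hydroxy-3,5-bis(3-methylbut-2-en-1-yl)-4,6-bis[(triisopropylsilyl)oxy]phenyl}-2-methoxyethan-1-one F3, and MOMCl with NaH in DMF would convert F3 into 18.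

**Step 3.** The most likely failure is self-condensation of ketene 8 (dimerisation and oligomerisation) outrunning its cycloaddition to 6, together with hydrolytic loss of silicon from the vinylogous silyl ester 9 during isolation. The fallback sets out from 6 and returns at 9. Cycloaddition of 6 with dichloroketene, which is more electrophilic and does not dimerise (trichloroacetyl chloride, zinc–copper couple, Et2O), would give 4,4-dichloro-2-(3-methylbut-2-en-1-yl)-3-[(triisopropylsilyl)oxy]cyclobut-2-en-1-one F4. Radical dechlorination under neutral conditions (Bu3SnH, Et3B/air, toluene, 0 °C) would then give 9.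

**Step 6.** Three processes could defeat the ring lithiation and acylation:
- lateral deprotonation at the benzylic and allylic CH2 of the prenyl group next to the acetal oxygen;
- migration of silicon from the neighbouring oxygen to the lithiated carbon;
- proton transfer from 16 to the hindered aryllithium, which returns 15.

The fallback sets out from 14 and returns at 18, bringing the carbon in by a magnesium-mediated phenol formylation that needs no aryllithium. Casnati–Skattebøl ortho-formylation of 14 (MgCl2, Et3N, paraformaldehyde, MeCN, reflux) would give 2-hydroxy-3,5-bis(3-methylbut-2-en-1-yl)-4,6-bis[(triisopropylsilyl)oxy]benzaldehyde F5. Protection (MOMCl, i-Pr2NEt) would give 2-(methoxymethoxy)-3,5-bis(3-methylbut-2-en-1-yl)-4,6-bis[(triisopropylsilyl)oxy]benzaldehyde F6. Addition of methoxymethyllithium (from tributyl(methoxymethyl)stannane and n-BuLi, THF, −78 °C) would give 2-methoxy-1-{2-(methoxymethoxy)-3,5-bis(3-methylbut-2-en-1-yl)-4,6-bis[(triisopropylsilyl)oxy]phenyl}ethan-1-ol F7, and oxidation with Dess–Martin periodinane would give 18.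

**Step 8.** The most likely failure is slow acyl transfer from the electron-rich ester to the chelated, hindered enolate. The liberated methoxide could then attack the aryl silyl ethers, or silicon could migrate from the oxygen ortho to the ketone onto the enolate oxygen. The fallback sets out from 18 and returns at 22, replacing the ester by an aldehyde. 3,4-Bis[(triisopropylsilyl)oxy]benzaldehyde F8 would be made from 3,4-dihydroxybenzaldehyde in the way 20 is made from 19. Aldol addition of enolate 21 to F8 at −78 °C would give 3-hydroxy-1-{2-(methoxymethoxy)-3,5-bis(3-methylbut-2-en-1-yl)-4,6-bis[(triisopropylsilyl)oxy]phenyl}-3-{3,4-bis[(triisopropylsilyl)oxy]phenyl}-2-methoxypropan-1-one F9 as a mixture of diastereomers. Oxidation with Dess–Martin periodinane would converge on 22.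

## Further compounds

F1 | step 4 | 2-methoxy-1-(2,4,6-trihydroxyphenyl)ethan-1-one | COCC(=O)c1c(O)cc(O)cc1O
F2 | step 4 | 1-[2,4,6-trihydroxy-3,5-bis(3-methylbut-2-en-1-yl)phenyl]-2-methoxyethan-1-one | COCC(=O)c1c(O)c(CC=C(C)C)c(O)c(CC=C(C)C)c1O
F3 | step 4 | 1-{2-hydroxy-3,5-bis(3-methylbut-2-en-1-yl)-4,6-bis[(triisopropylsilyl)oxy]phenyl}-2-methoxyethan-1-one | COCC(=O)c1c(O)c(CC=C(C)C)c(O[Si](C(C)C)(C(C)C)C(C)C)c(CC=C(C)C)c1O[Si](C(C)C)(C(C)C)C(C)C
F4 | step 3 | 4,4-dichloro-2-(3-methylbut-2-en-1-yl)-3-[(triisopropylsilyl)oxy]cyclobut-2-en-1-one | O=C1C(CC=C(C)C)=C(O[Si](C(C)C)(C(C)C)C(C)C)C1(Cl)Cl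
F5 | step 6 | 2-hydroxy-3,5-bis(3-methylbut-2-en-1-yl)-4,6-bis[(triisopropylsilyl)oxy]benzaldehyde | O=Cc1c(O)c(CC=C(C)C)c(O[Si](C(C)C)(C(C)C)C(C)C)c(CC=C(C)C)c1O[Si](C(C)C)(C(C)C)C(C)C
F6 | step 6 | 2-(methoxymethoxy)-3,5-bis(3-methylbut-2-en-1-yl)-4,6-bis[(triisopropylsilyl)oxy]benzaldehyde | O=Cc1c(OCOC)c(CC=C(C)C)c(O[Si](C(C)C)(C(C)C)C(C)C)c(CC=C(C)C)c1O[Si](C(C)C)(C(C)C)C(C)C
F7 | step 6 | 2-methoxy-1-{2-(methoxymethoxy)-3,5-bis(3-methylbut-2-en-1-yl)-4,6-bis[(triisopropylsilyl)oxy]phenyl}ethan-1-ol (racemic) | COCC(O)c1c(OCOC)c(CC=C(C)C)c(O[Si](C(C)C)(C(C)C)C(C)C)c(CC=C(C)C)c1O[Si](C(C)C)(C(C)C)C(C)C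
F8 | step 8 | 3,4-bis[(triisopropylsilyl)oxy]benzaldehyde | O=Cc1ccc(O[Si](C(C)C)(C(C)C)C(C)C)c(O[Si](C(C)C)(C(C)C)C(C)C)c1
F9 | step 8 | 3-hydroxy-1-{2-(methoxymethoxy)-3,5-bis(3-methylbut-2-en-1-yl)-4,6-bis[(triisopropylsilyl)oxy]phenyl}-3-{3,4-bis[(triisopropylsilyl)oxy]phenyl}-2-methoxypropan-1-one (mixture of racemic diastereomers) | COC(C(O)c1ccc(O[Si](C(C)C)(C(C)C)C(C)C)c(O[Si](C(C)C)(C(C)C)C(C)C)c1)C(=O)c1c(OCOC)c(CC=C(C)C)c(O[Si](C(C)C)(C(C)C)C(C)C)c(CC=C(C)C)c1O[Si](C(C)C)(C(C)C)C(C)C
A1 | alternative 1 | 1-[2,4,6-trihydroxy-3,5-bis(3-methylbut-2-en-1-yl)phenyl]ethan-1-one | CC(=O)c1c(O)c(CC=C(C)C)c(O)c(CC=C(C)C)c1O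
A2 | alternative 1 | (E)-1-[2-hydroxy-4,6-bis(methoxymethoxy)-3,5-bis(3-methylbut-2-en-1-yl)phenyl]-3-[3,4-bis(methoxymethoxy)phenyl]prop-2-en-1-one | COCOc1ccc(/C=C/C(=O)c2c(O)c(CC=C(C)C)c(OCOC)c(CC=C(C)C)c2OCOC)cc1OCOC
A3 | alternative 1 | 3-hydroxy-5,7-bis(methoxymethoxy)-2-[3,4-bis(methoxymethoxy)phenyl]-6,8-bis(3-methylbut-2-en-1-yl)-4H-chromen-4-one | COCOc1ccc(-c2oc3c(CC=C(C)C)c(OCOC)c(CC=C(C)C)c(OCOC)c3c(=O)c2O)cc1OCOC
A4 | alternative 2 | 3-methoxy-5,7-bis(methoxymethoxy)-6,8-bis(3-methylbut-2-en-1-yl)-4H-chromen-4-one | COc1coc2c(CC=C(C)C)c(OCOC)c(CC=C(C)C)c(OCOC)c2c1=O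
A5 | alternative 2 | [3,4-bis(methoxymethoxy)phenyl]boronic acid | COCOc1ccc(B(O)O)cc1OCOC
A6 | alternative 2 | 3-methoxy-5,7-bis(methoxymethoxy)-2-[3,4-bis(methoxymethoxy)phenyl]-6,8-bis(3-methylbut-2-en-1-yl)-4H-chromen-4-one | COCOc1ccc(-c2oc3c(CC=C(C)C)c(OCOC)c(CC=C(C)C)c(OCOC)c3c(=O)c2OC)cc1OCOC
A7 | alternative 3 | 5,7-dihydroxy-6,8-diiodo-3-methoxy-2-[3,4-bis(methoxymethoxy)phenyl]-4H-chromen-4-one | COCOc1ccc(-c2oc3c(I)c(O)c(I)c(O)c3c(=O)c2OC)cc1OCOC
A8 | alternative 3 | 4,4,5,5-tetramethyl-2-(3-methylbut-2-en-1-yl)-1,3,2-dioxaborolane | CC(C)=CCB1OC(C)(C)C(C)(C)O1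
A9 | alternative 3 | 5,7-dihydroxy-3-methoxy-2-[3,4-bis(methoxymethoxy)phenyl]-6,8-bis(3-methylbut-2-en-1-yl)-4H-chromen-4-one | COCOc1ccc(-c2oc3c(CC=C(C)C)c(O)c(CC=C(C)C)c(O)c3c(=O)c2OC)cc1OCOC
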